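The benzene ring is disconnected at C4a–C5 and C7–C8: C5–C7 come from a 4-alkoxyacetoacetate, C8 from a formyl carbon, and both are condensed onto a cyclohexanone that already carries C1, C4, C11 and C15. Two features are exploited: the saturated ring C1–C4, with its C1 side chain trans to the C4 methyl, is the trans-dihydrocarvone pattern, and the arene C5-OH/C6-OH/C7-CO2H is a 3-alkoxysalicylate. One Knoevenagel–aldol benzannulation of hydroxymethylene ketone 16, which bears the complete silyl-protected side chain, with keto ester 20 closes the arene. Benzyl ether, tert-butyl ester and TBDPS are chosen so that three mild steps finish the synthesis.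

Key step: step 14

Remarks on the chemistry (assumptions):
- Numbering: tetralin C1 bears the side chain, C4 the methyl, C4a/C8a are the fusion carbons next to C4/C1, then C5-OH, C6-OH, C7-CO2H, C8-H; the side chain is C11(CH3), C12–C14, C15(CH3), C16H2O.
- The O-alkyl groups of the keto ester and the silyl group are treated as freely chosen protecting groups (benzyl, tert-butyl, TBDPS); the carbon skeletons of 16 and 22 are those of the disconnection.
- The sense of induction in step 5 is ligand-controlled and is not assigned here from first principles; both ligand antipodes are commercial, and the one written stands for the antipode that gives the 11S ester.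

Step 1
Reactants: 1 (R)-carvone
Product: 2 (2R,5R)-2-methyl-5-(prop-1-en-2-yl)cyclohexan-1-one (trans-dihydrocarvone)
Conditions: L-Selectride (1.05 equiv), THF, −78 °C; then 1 M HCl, 0 °C
Reagents that add atoms: none
Why: Conjugate (1,4-) hydride reduction of the enone by a hindered trialkylborohydride with protonation of the enolate on work-up; the new α-methyl centre (future C4) should end mainly as the diequatorial trans epimer, the minor cis epimer is removed by chromatography, and the centre is re-equilibrated in steps 11–14 in any case.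

Step 2
Reactants: 2 trans-dihydrocarvone
Product: 3 (6R,9R)-6-methyl-9-(prop-1-en-2-yl)-1,4-dioxaspiro[4.5]decane
Conditions: HOCH2CH2OH, p-TsOH·H2O (cat.), benzene, reflux, Dean–Stark
Reagents that add atoms: ethylene glycol OCCO
Why: Acid-catalysed ketalisation with azeotropic removal of water, which masks the ring ketone through steps 3–10 and freezes the α-methyl centre.

Step 3
Reactants: 3 ketal
Product: 5 1-[(7R,10R)-10-methyl-1,4-dioxaspiro[4.5]decan-7-yl]ethan-1-one (methyl ketone), via secondary ozonide 4 (not isolated)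
Conditions: O3, CH2Cl2, −78 °C; then Me2S, −78 °C → rt
Reagents that add atoms: ozone [O-][O+]=O
Why: Ozonolysis with reductive work-up cleaves the only alkene to the methyl ketone while the ketal stays inert.

Step 4
Reactants: 5 methyl ketone
Product: 6 ethyl (2E)-3-[(7R,10R)-10-methyl-1,4-dioxaspiro[4.5]decan-7-yl]but-2-enoate
Conditions: (EtO)2P(O)CH2CO2Et (2 equiv), NaH (1.9 equiv), THF, 0 °C → reflux
Reagents that add atoms: triethyl phosphonoacetate CCOC(=O)CP(=O)(OCC)OCC
Why: Horner–Wadsworth–Emmons olefination of the methyl ketone, E-selective because the ester ends up anti to the bulky ring substituent (the minor Z isomer is removed by chromatography); the phosphonate anion, kept in excess over NaH, is too weak a base to enolise the ketone, so the adjacent ring stereocentre is preserved.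

Step 5
Reactants: 6 E-enoate
Product: 7 ethyl (3S)-3-[(7R,10R)-10-methyl-1,4-dioxaspiro[4.5]decan-7-yl]butanoate
Conditions: Cu(OAc)2·H2O (5 mol%), (S)-DTBM-SEGPHOS (5.5 mol%), (EtO)2MeSiH (3 equiv), t-BuOH (2 equiv), toluene, 0 °C → rt
Reagents that add atoms: none
Why: Asymmetric conjugate reduction of a β,β-disubstituted enoate by a bisphosphine-ligated copper hydride, in which hydride delivery to one face of the geometrically pure E-alkene sets C11 as S under ligand (reagent) control.

Step 6
Reactants: 7 saturated ester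
Product: 8 (3S)-3-[(7R,10R)-10-methyl-1,4-dioxaspiro[4.5]decan-7-yl]butanal
Conditions: DIBAL-H (1.1 equiv), CH2Cl2, −78 °C; then MeOH, aq. Rochelle salt
Reagents that add atoms: none
Why: Partial reduction of the ester by DIBAL-H, whose tetrahedral aluminium hemiacetal is stable at −78 °C and releases the aldehyde only on work-up; the ketal is inert and C11, β to the carbonyl group, cannot epimerise.

Step 7
Reactants: 9 (S)-3-bromo-2-methylpropan-1-ol
Product: 10 tert-butyl{[(2S)-3-bromo-2-methylpropyl]oxy}diphenylsilane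
Conditions: TBDPSCl, imidazole, CH2Cl2, 0 °C → rt
Reagents that add atoms: tert-butyl(chloro)diphenylsilane CC(C)(C)[Si](Cl)(c1ccccc1)c1ccccc1
Why: Imidazole-promoted silylation of the primary alcohol, which does not involve the stereocentre; TBDPS is chosen because it survives the aqueous acid of step 11.

Step 8
Reactants: 10 bromide
Product: 11 [(2S)-3-{[tert-butyl(diphenyl)silyl]oxy}-2-methylpropyl](triphenyl)phosphonium bromide
Conditions: PPh3 (1.5 equiv), MeCN, reflux
Reagents that add atoms: triphenylphosphine c1ccc(cc1)P(c1ccccc1)c1ccccc1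
Why: SN2 quaternisation of triphenylphosphine by the primary bromide, slow at this β-branched carbon but clean, with the stereocentre untouched.

Step 9
Reactants: 11 phosphonium bromide; 8 aldehyde
Product: 13 tert-butyl{[(2R,3Z,6S)-2-methyl-6-[(7R,10R)-10-methyl-1,4-dioxaspiro[4.5]decan-7-yl]hept-3-en-1-yl]oxy}diphenylsilane, via phosphorus ylide 12 (not isolated)
Conditions: 11 (1.3 equiv), NaHMDS, THF, 0 °C; then 8, −78 °C → rt
Reagents that add atoms: none
Why: Wittig olefination with a non-stabilised ylide joins C13 to C14; the alkene geometry (mainly Z) is irrelevant, and C15, whose hydrogen is not acidic, keeps the configuration of 9.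

Step 10
Reactants: 13 alkene
Product: 14 tert-butyl{[(2R,6S)-2-methyl-6-[(7R,10R)-10-methyl-1,4-dioxaspiro[4.5]decan-7-yl]heptyl]oxy}diphenylsilane
Conditions: H2 (1 atm), 5% Pt/C, EtOAc, rt
Reagents that add atoms: none
Why: Heterogeneous catalytic hydrogenation of the disubstituted alkene, with platinum used instead of palladium to suppress double-bond migration toward C15, which would scramble that centre.

Step 11
Reactants: 14 ketal
Product: 15 (2R,5R)-5-[(2S,6R)-7-{[tert-butyl(diphenyl)silyl]oxy}-6-methylheptan-2-yl]-2-methylcyclohexan-1-one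
Conditions: 2 M aq. HCl, THF, rt
Reagents that add atoms: water O
Why: Acid-catalysed hydrolysis of the dioxolane, which the TBDPS ether tolerates, while any C4 epimer equilibrates through the enol toward the diequatorial trans ketone.

Step 12
Reactants: 15 ketone
Product: 16 (2Z,3S,6R)-3-[(2S,6R)-7-{[tert-butyl(diphenyl)silyl]oxy}-6-methylheptan-2-yl]-2-(hydroxymethylidene)-6-methylcyclohexan-1-one
Conditions: HCO2Et (5 equiv), NaH (2 equiv), EtOH (cat.), THF, 0 °C → rt; then 1 M HCl
Reagents that add atoms: ethyl formate CCOC=O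
Why: Crossed Claisen condensation (formylation) with ethyl formate, funnelled to the C8a methylene because only there does acylation give a stabilised β-ketoaldehyde enolate; the enolisable C4 centre settles as the equatorial trans epimer.

Step 13
Reactants: 17 (benzyloxy)acetyl chloride; 18 Meldrum's acid (2,2-dimethyl-1,3-dioxane-4,6-dione)
Product: 20 tert-butyl 4-(benzyloxy)-3-oxobutanoate, via acyl Meldrum's acid 19 (not isolated)
Conditions: pyridine (2 equiv), CH2Cl2, 0 °C → rt; then t-BuOH, toluene, 90 °C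
Reagents that add atoms: tert-butanol CC(C)(C)O
Why: C-Acylation of Meldrum's acid followed by thermal alcoholysis through an acylketene, a standard β-keto ester synthesis that installs a benzyl ether and a tert-butyl ester, both removable by one Lewis acid at the end.

Step 14
Reactants: 16 hydroxymethylene ketone; 20 tert-butyl 4-(benzyloxy)-3-oxobutanoate
Product: 22 tert-butyl (5R,8S)-4-(benzyloxy)-8-[(2S,6R)-7-{[tert-butyl(diphenyl)silyl]oxy}-6-methylheptan-2-yl]-3-hydroxy-5-methyl-5,6,7,8-tetrahydronaphthalene-2-carboxylate, via Knoevenagel adduct 21 (not isolated)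
Conditions: piperidine (0.2 equiv), AcOH (0.2 equiv), 4 Å MS, toluene, 60 °C; then t-BuOK (2 equiv), t-BuOH, 50 °C; then 1 M HCl
Reagents that add atoms: none
Why: Proposed new method: amine–acid catalysis condenses the doubly activated methylene of 20 (future C7) with the formyl-level carbon C8 of 16 to give 21, whose only remaining enolisable site, the benzyloxy-bearing carbon (future C5), then adds as its enolate to the ring ketone C4a; E1cB loss of water and a prototropic shift of the C8a hydrogen (4H-cyclohexa-2,5-dienone to phenol) give the phenoxide of 22 without any redox reagent. The closest known reaction type is the base-mediated [3+3] condensation of 2-(hydroxymethylene)cycloalkanones with dialkyl 3-oxoglutarates to hydroxyisophthalates, together with the γ-aldol closure of acetoacetate Knoevenagel adducts in the Hagemann ester synthesis; what is new is a second nucleophilic carbon that is activated by one carbonyl group only and carries an alkoxy group. The benzene ring closes by a 6-(enolendo)-exo-trig aldol addition of C5 to C4a, after the intermolecular Knoevenagel bond C7–C8 has been made. No stereocentre is created: C1, C11 and C15 are not enolisable, and the enolisable C4 sits as the equatorial trans epimer in ketones 16 and 21 until aromatisation fixes it as a benzylic centre. The regiochemistry needed (ester next to C8-H, benzyloxy next to C4a) is secured by the ranking of the reacting sites, since the more acidic methylene meets the more electrophilic and unhindered formyl carbon first, and the tert-butyl ester blocks both lactonisation of the ring enol to a 2-pyranone and transesterification.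

Step 15
Reactants: 22 silyl ether
Product: 23 tert-butyl (5R,8S)-4-(benzyloxy)-3-hydroxy-8-[(2S,6R)-7-hydroxy-6-methylheptan-2-yl]-5-methyl-5,6,7,8-tetrahydronaphthalene-2-carboxylate
Conditions: HF·pyridine, pyridine/THF, 0 °C → rt
Reagents that add atoms: none
Why: Fluoride-induced cleavage of the silyl ether, driven by Si–F bond formation, in a buffered medium that leaves tert-butyl ester, benzyl ether and phenol untouched.

Step 16
Reactants: 23 alcohol; 24 ferulic acid
Product: 25 tert-butyl (5R,8S)-4-(benzyloxy)-3-hydroxy-8-[(2S,6R)-7-{[(2E)-3-(4-hydroxy-3-methoxyphenyl)prop-2-enoyl]oxy}-6-methylheptan-2-yl]-5-methyl-5,6,7,8-tetrahydronaphthalene-2-carboxylate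
Conditions: 24 (1.5 equiv), PPh3, DIAD, THF, 0 °C → rt
Reagents that add atoms: none
Why: Mitsunobu esterification, in which the alkoxyphosphonium ion of the primary alcohol is attacked by the carboxylate of 24; the carboxylic acid is far more acidic than either phenol, so neither the chelated C6 phenol nor the phenol of 24 needs protection, and C16 is not stereogenic.

Step 17
Reactants: 25 protected ester
Product: 26 (5R,8S)-3,4-dihydroxy-8-[(2S,6R)-7-{[(2E)-3-(4-hydroxy-3-methoxyphenyl)prop-2-enoyl]oxy}-6-methylheptan-2-yl]-5-methyl-5,6,7,8-tetrahydronaphthalene-2-carboxylic acid (target)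
Conditions: BCl3 (6 equiv), C6HMe5 (10 equiv), CH2Cl2, −78 → −40 °C; then MeOH/H2O
Reagents that add atoms: none
Why: Lewis-acid dealkylation with a non-basic cation scavenger: BCl3 cleaves the aryl benzyl ether and the tert-butyl ester at low temperature, pentamethylbenzene traps the benzyl cation, and the cinnamate ester, its alkene and the guaiacyl methyl ether (no chelating ortho carbonyl) should survive.

Compound list
1 | (R)-carvone | CC1=CC[C@H](CC1=O)C(C)=C | starting material
2 | (2R,5R)-2-methyl-5-(prop-1-en-2-yl)cyclohexan-1-one | CC(=C)[C@@H]1CC[C@@H](C)C(=O)C1 | intermediate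
3 | (6R,9R)-6-methyl-9-(prop-1-en-2-yl)-1,4-dioxaspiro[4.5]decane | CC(=C)[C@@H]1CC[C@@H](C)C2(OCCO2)C1 | intermediate
4 | 3-methyl-3-[(7R,10R)-10-methyl-1,4-dioxaspiro[4.5]decan-7-yl]-1,2,4-trioxolane (trioxolane carbon undefined) | CC1(OOCO1)[C@@H]2CC[C@@H](C)C3(OCCO3)C2 | intermediate (not isolated)
5 | 1-[(7R,10R)-10-methyl-1,4-dioxaspiro[4.5]decan-7-yl]ethan-1-one | CC(=O)[C@@H]1CC[C@@H](C)C2(OCCO2)C1 | intermediate
6 | ethyl (2E)-3-[(7R,10R)-10-methyl-1,4-dioxaspiro[4.5]decan-7-yl]but-2-enoate | CCOC(=O)/C=C(\C)[C@@H]1CC[C@@H](C)C2(OCCO2)C1 | intermediate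
7 | ethyl (3S)-3-[(7R,10R)-10-methyl-1,4-dioxaspiro[4.5]decan-7-yl]butanoate | CCOC(=O)C[C@H](C)[C@@H]1CC[C@@H](C)C2(OCCO2)C1 | intermediate
8 | (3S)-3-[(7R,10R)-10-methyl-1,4-dioxaspiro[4.5]decan-7-yl]butanal | O=CC[C@H](C)[C@@H]1CC[C@@H](C)C2(OCCO2)C1 | intermediate
9 | (S)-3-bromo-2-methylpropan-1-ol | OC[C@H](C)CBr | starting material
10 | tert-butyl{[(2S)-3-bromo-2-methylpropyl]oxy}diphenylsilane | CC(C)(C)[Si](c1ccccc1)(c1ccccc1)OC[C@H](C)CBr | intermediate
11 | [(2S)-3-{[tert-butyl(diphenyl)silyl]oxy}-2-methylpropyl](triphenyl)phosphonium bromide | CC(C)(C)[Si](c1ccccc1)(c1ccccc1)OC[C@H](C)C[P+](c1ccccc1)(c1ccccc1)c1ccccc1.[Br-] | intermediate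
12 | [(2S)-3-{[tert-butyl(diphenyl)silyl]oxy}-2-methylpropylidene](triphenyl)phosphorane | CC(C)(C)[Si](c1ccccc1)(c1ccccc1)OC[C@H](C)C=P(c1ccccc1)(c1ccccc1)c1ccccc1 | intermediate (not isolated)
13 | tert-butyl{[(2R,3Z,6S)-2-methyl-6-[(7R,10R)-10-methyl-1,4-dioxaspiro[4.5]decan-7-yl]hept-3-en-1-yl]oxy}diphenylsilane | CC(C)(C)[Si](c1ccccc1)(c1ccccc1)OC[C@H](C)/C=C\C[C@H](C)[C@@H]2CC[C@@H](C)C3(OCCO3)C2 | intermediate
14 | tert-butyl{[(2R,6S)-2-methyl-6-[(7R,10R)-10-methyl-1,4-dioxaspiro[4.5]decan-7-yl]heptyl]oxy}diphenylsilane | CC(C)(C)[Si](c1ccccc1)(c1ccccc1)OC[C@H](C)CCC[C@H](C)[C@@H]2CC[C@@H](C)C3(OCCO3)C2 | intermediate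
15 | (2R,5R)-5-[(2S,6R)-7-{[tert-butyl(diphenyl)silyl]oxy}-6-methylheptan-2-yl]-2-methylcyclohexan-1-one | CC(C)(C)[Si](c1ccccc1)(c1ccccc1)OC[C@H](C)CCC[C@H](C)[C@@H]2CC[C@@H](C)C(=O)C2 | intermediate
16 | (2Z,3S,6R)-3-[(2S,6R)-7-{[tert-butyl(diphenyl)silyl]oxy}-6-methylheptan-2-yl]-2-(hydroxymethylidene)-6-methylcyclohexan-1-one | CC(C)(C)[Si](c1ccccc1)(c1ccccc1)OC[C@H](C)CCC[C@H](C)[C@@H]2CC[C@@H](C)C(=O)/C2=C\O | intermediate
17 | (benzyloxy)acetyl chloride | O=C(Cl)COCc1ccccc1 | starting material
18 | Meldrum's acid (2,2-dimethyl-1,3-dioxane-4,6-dione) | CC1(C)OC(=O)CC(=O)O1 | starting material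
19 | 5-[2-(benzyloxy)-1-hydroxyethylidene]-2,2-dimethyl-1,3-dioxane-4,6-dione | CC1(C)OC(=O)C(=C(O)COCc2ccccc2)C(=O)O1 | intermediate (not isolated)
20 | tert-butyl 4-(benzyloxy)-3-oxobutanoate | CC(C)(C)OC(=O)CC(=O)COCc1ccccc1 | intermediate
21 | tert-butyl 4-(benzyloxy)-2-({(2S,5R)-2-[(2S,6R)-7-{[tert-butyl(diphenyl)silyl]oxy}-6-methylheptan-2-yl]-5-methyl-6-oxocyclohexyl}methylidene)-3-oxobutanoate (ring C1 and alkene geometry undefined) | CC(C)(C)[Si](c1ccccc1)(c1ccccc1)OC[C@H](C)CCC[C@H](C)[C@@H]2CC[C@@H](C)C(=O)C2C=C(C(=O)OC(C)(C)C)C(=O)COCc3ccccc3 | intermediate (not isolated)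
22 | tert-butyl (5R,8S)-4-(benzyloxy)-8-[(2S,6R)-7-{[tert-butyl(diphenyl)silyl]oxy}-6-methylheptan-2-yl]-3-hydroxy-5-methyl-5,6,7,8-tetrahydronaphthalene-2-carboxylate | CC(C)(C)[Si](c1ccccc1)(c1ccccc1)OC[C@H](C)CCC[C@H](C)[C@@H]2CC[C@@H](C)c3c2cc(C(=O)OC(C)(C)C)c(O)c3OCc4ccccc4 | intermediate
23 | tert-butyl (5R,8S)-4-(benzyloxy)-3-hydroxy-8-[(2S,6R)-7-hydroxy-6-methylheptan-2-yl]-5-methyl-5,6,7,8-tetrahydronaphthalene-2-carboxylate | OC[C@H](C)CCC[C@H](C)[C@@H]1CC[C@@H](C)c2c1cc(C(=O)OC(C)(C)C)c(O)c2OCc3ccccc3 | intermediate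
24 | ferulic acid | COc1cc(/C=C/C(=O)O)ccc1O | starting material
25 | tert-butyl (5R,8S)-4-(benzyloxy)-3-hydroxy-8-[(2S,6R)-7-{[(2E)-3-(4-hydroxy-3-methoxyphenyl)prop-2-enoyl]oxy}-6-methylheptan-2-yl]-5-methyl-5,6,7,8-tetrahydronaphthalene-2-carboxylate | COc1cc(/C=C/C(=O)OC[C@H](C)CCC[C@H](C)[C@@H]2CC[C@@H](C)c3c2cc(C(=O)OC(C)(C)C)c(O)c3OCc4ccccc4)ccc1O | intermediate
26 | (5R,8S)-3,4-dihydroxy-8-[(2S,6R)-7-{[(2E)-3-(4-hydroxy-3-methoxyphenyl)prop-2-enoyl]oxy}-6-methylheptan-2-yl]-5-methyl-5,6,7,8-tetrahydronaphthalene-2-carboxylic acid | COc1cc(/C=C/C(=O)OC[C@H](C)CCC[C@H](C)[C@@H]2CC[C@@H](C)c3c2cc(C(=O)O)c(O)c3O)ccc1O | target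

Total step count: 17.
Longest linear sequence: 14 steps (steps 1–6, 9–12 and 14–17, from (R)-carvone).

Steps most likely to fail

1. Step 14 (the labelled step). The second nucleophilic carbon may fail to add to the hindered ring ketone, the Knoevenagel adduct may drain into O-cyclised pyran products, and C4 may partly epimerise before aromatisation locks it. The fallback uses known chemistry only and replaces the condensation by a pyranone cycloaddition; it sets out from 16 and comes back to the route at 26.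
 - Compound 16 is condensed with dimethyl malonate (piperidinium acetate, toluene, reflux; Knoevenagel condensation, then lactonisation by the ring enol) to methyl (5S,8R)-5-[(2S,6R)-7-{[tert-butyl(diphenyl)silyl]oxy}-6-methylheptan-2-yl]-8-methyl-2-oxo-5,6,7,8-tetrahydro-2H-chromene-3-carboxylate F1.
 - This electron-poor 2-pyranone undergoes an inverse-electron-demand Diels–Alder reaction with 1,1,2-trimethoxyethene (mesitylene, 140 °C); loss of CO2 and methanol should give methyl (5R,8S)-8-[(2S,6R)-7-{[tert-butyl(diphenyl)silyl]oxy}-6-methylheptan-2-yl]-3,4-dimethoxy-5-methyl-5,6,7,8-tetrahydronaphthalene-2-carboxylate F2, with the ester next to C8-H.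
 - BBr3 (CH2Cl2, −78 °C → rt) followed by aqueous LiOH removes the two methyl ethers, the silyl ether and the methyl ester, giving (5R,8S)-3,4-dihydroxy-8-[(2S,6R)-7-hydroxy-6-methylheptan-2-yl]-5-methyl-5,6,7,8-tetrahydronaphthalene-2-carboxylic acid F3.
 - Benzyl bromide/K2CO3 (DMF) alkylates the acid and both phenols but not the aliphatic alcohol, giving benzyl (5R,8S)-3,4-bis(benzyloxy)-8-[(2S,6R)-7-hydroxy-6-methylheptan-2-yl]-5-methyl-5,6,7,8-tetrahydronaphthalene-2-carboxylate F4.
 - Mitsunobu esterification with 24 gives benzyl (5R,8S)-3,4-bis(benzyloxy)-8-[(2S,6R)-7-{[(2E)-3-(4-hydroxy-3-methoxyphenyl)prop-2-enoyl]oxy}-6-methylheptan-2-yl]-5-methyl-5,6,7,8-tetrahydronaphthalene-2-carboxylate F5, and BCl3/pentamethylbenzene as in step 17 gives 26.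

2. Step 5. Facial selectivity at C11 may be poor if the ligand and the adjacent ring stereocentre are mismatched, or the hindered enoate may react sluggishly. The fallback switches to hydroxyl-directed asymmetric hydrogenation; it sets out from 6 and comes back at 8.
 - DIBAL-H (2.2 equiv, CH2Cl2, −78 °C) reduces 6 to (2E)-3-[(7R,10R)-10-methyl-1,4-dioxaspiro[4.5]decan-7-yl]but-2-en-1-ol F6.
 - Hydrogenation with Ru(OAc)2[(S)-BINAP] (H2 under pressure, MeOH) should give (3S)-3-[(7R,10R)-10-methyl-1,4-dioxaspiro[4.5]decan-7-yl]butan-1-ol F7. The antipode is chosen by analogy with the geraniol to (R)-citronellol sense of this catalyst; the descriptor changes because the ring carbon outranks the hydroxyethyl arm.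
 - Dess–Martin oxidation returns aldehyde 8.

3. Step 17. Cleavage of the benzyl ether or tert-butyl ester may be incomplete at the low temperature needed, and on warming boron may attack the guaiacyl methyl ether or the cinnamate ester. The fallback removes the benzyl group before the alkene is present and finishes with acid only; it sets out from 23 and comes back at 26.
 - Hydrogenolysis of 23 (H2, Pd/C, EtOAc) gives tert-butyl (5R,8S)-3,4-dihydroxy-8-[(2S,6R)-7-hydroxy-6-methylheptan-2-yl]-5-methyl-5,6,7,8-tetrahydronaphthalene-2-carboxylate F8.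
 - Mitsunobu esterification with 24 (phenols tolerated) gives tert-butyl (5R,8S)-3,4-dihydroxy-8-[(2S,6R)-7-{[(2E)-3-(4-hydroxy-3-methoxyphenyl)prop-2-enoyl]oxy}-6-methylheptan-2-yl]-5-methyl-5,6,7,8-tetrahydronaphthalene-2-carboxylate F9.
 - TFA/CH2Cl2 with triethylsilane (0 °C → rt) cleaves the tert-butyl ester to give 26.

Further compounds
F1 | step 14 | methyl (5S,8R)-5-[(2S,6R)-7-{[tert-butyl(diphenyl)silyl]oxy}-6-methylheptan-2-yl]-8-methyl-2-oxo-5,6,7,8-tetrahydro-2H-chromene-3-carboxylate | CC(C)(C)[Si](c1ccccc1)(c1ccccc1)OC[C@H](C)CCC[C@H](C)[C@@H]2CC[C@@H](C)C3=C2C=C(C(=O)OC)C(=O)O3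
F2 | step 14 | methyl (5R,8S)-8-[(2S,6R)-7-{[tert-butyl(diphenyl)silyl]oxy}-6-methylheptan-2-yl]-3,4-dimethoxy-5-methyl-5,6,7,8-tetrahydronaphthalene-2-carboxylate | CC(C)(C)[Si](c1ccccc1)(c1ccccc1)OC[C@H](C)CCC[C@H](C)[C@@H]2CC[C@@H](C)c3c2cc(C(=O)OC)c(OC)c3OC
F3 | step 14 | (5R,8S)-3,4-dihydroxy-8-[(2S,6R)-7-hydroxy-6-methylheptan-2-yl]-5-methyl-5,6,7,8-tetrahydronaphthalene-2-carboxylic acid | OC[C@H](C)CCC[C@H](C)[C@@H]1CC[C@@H](C)c2c1cc(C(=O)O)c(O)c2O
F4 | step 14 | benzyl (5R,8S)-3,4-bis(benzyloxy)-8-[(2S,6R)-7-hydroxy-6-methylheptan-2-yl]-5-methyl-5,6,7,8-tetrahydronaphthalene-2-carboxylate | OC[C@H](C)CCC[C@H](C)[C@@H]1CC[C@@H](C)c2c1cc(C(=O)OCc3ccccc3)c(OCc3ccccc3)c2OCc3ccccc3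
F5 | step 14 | benzyl (5R,8S)-3,4-bis(benzyloxy)-8-[(2S,6R)-7-{[(2E)-3-(4-hydroxy-3-methoxyphenyl)prop-2-enoyl]oxy}-6-methylheptan-2-yl]-5-methyl-5,6,7,8-tetrahydronaphthalene-2-carboxylate | COc1cc(/C=C/C(=O)OC[C@H](C)CCC[C@H](C)[C@@H]2CC[C@@H](C)c3c2cc(C(=O)OCc4ccccc4)c(OCc4ccccc4)c3OCc4ccccc4)ccc1O
F6 | step 5 | (2E)-3-[(7R,10R)-10-methyl-1,4-dioxaspiro[4.5]decan-7-yl]but-2-en-1-ol | OC/C=C(\C)[C@@H]1CC[C@@H](C)C2(OCCO2)C1
F7 | step 5 | (3S)-3-[(7R,10R)-10-methyl-1,4-dioxaspiro[4.5]decan-7-yl]butan-1-ol | OCC[C@H](C)[C@@H]1CC[C@@H](C)C2(OCCO2)C1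
F8 | step 17 | tert-butyl (5R,8S)-3,4-dihydroxy-8-[(2S,6R)-7-hydroxy-6-methylheptan-2-yl]-5-methyl-5,6,7,8-tetrahydronaphthalene-2-carboxylate | OC[C@H](C)CCC[C@H](C)[C@@H]1CC[C@@H](C)c2c1cc(C(=O)OC(C)(C)C)c(O)c2O
F9 | step 17 | tert-butyl (5R,8S)-3,4-dihydroxy-8-[(2S,6R)-7-{[(2E)-3-(4-hydroxy-3-methoxyphenyl)prop-2-enoyl]oxy}-6-methylheptan-2-yl]-5-methyl-5,6,7,8-tetrahydronaphthalene-2-carboxylate | COc1cc(/C=C/C(=O)OC[C@H](C)CCC[C@H](C)[C@@H]2CC[C@@H](C)c3c2cc(C(=O)OC(C)(C)C)c(O)c3O)ccc1O
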